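**Assumption:** the target is numbered as a germacran-12,6-olide (C6 = enol-lactone carbon, C8 = methacrylate carbon, C2 = acetate carbon, C4 = tertiary carbinol, C13 = CH2OH). Its presumed biosynthesis is taken as C6–C7 closure of a farnesyl chain, 6,12-lactonisation, and opening of a 4,5-epoxide by the C6 dienolate (glaucolide → hirsutinolide logic). Read this way the target is (1(10)Z,2R,4S,5E,8R).

## Retrosynthetic overview

1. Target ⇐ its 13-O-TBS ether (one desilylation).
2. That ether ⇐ an acyclic epoxy aldehyde carrying a (Z)-enol triflate, in one cascade: Ni/Cr C6–C7 closure forms the ten-membered carbocycle first, the C6 alkoxide then closes the butenolide (second ring), and the C6 dienolate opens the 4,5-epoxide (Δ5, 4-OH).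
3. Epoxy aldehyde ⇐ Z-enal + prenal dienol ether (vinylogous aldol sets C2; enal epoxidation sets C4).
4. (Z)-Enol triflate ⇐ α-acyloxy aldehyde + α-diazo ester (C7–C11 bond, then chelate-controlled triflation).
5. α-Acyloxy aldehyde ⇐ (R)-δ-lactone ⇐ crotonaldehyde + senecioate dienolate (sets C8 and the 1(10)-Z olefin).

Where a catalyst antipode is named in steps 2, 11 and 13, the facial sense is assigned by analogy with the parent reactions and would be confirmed (Mosher ester or optical rotation) before scale-up.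

## Route

Step 1
Reactants: 1 methyl 3-methylbut-2-enoate
Product: 2 1-methoxy-3-methyl-1-(trimethylsilyloxy)buta-1,3-diene
Conditions: LDA, THF, −78 °C; TMSCl
Reagents that add atoms: chlorotrimethylsilane, C[Si](C)(C)Cl
Why: Kinetic γ-deprotonation of the senecioate and O-silylation give the silyl dienolate (silyl ketene acetal formation); no stereocentre is formed.

Step 2
Reactants: 2 1-methoxy-3-methyl-1-(trimethylsilyloxy)buta-1,3-diene; 3 (E)-but-2-enal
Product: 5 (6R)-4-methyl-6-[(1E)-prop-1-enyl]-5,6-dihydro-2H-pyran-2-one, via copper aldolate 4 (not isolated)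
Conditions: Cu(OTf)2/(R)-Tol-BINAP (10 mol%), Bu4N[Ph3SiF2] (20 mol%), THF, rt
Reagents that add atoms: none
Why: Catalytic asymmetric vinylogous Mukaiyama aldol (CuF·Tol-BINAP dienolate chemistry): the chiral copper dienolate attacks the Re face of the enal through its γ-carbon to set C8 (R), and the (Z)-aldolate lactonises, which locks the future 1(10)-olefin as Z.

Step 3
Reactants: 5 (6R)-4-methyl-6-[(1E)-prop-1-enyl]-5,6-dihydro-2H-pyran-2-one
Product: 7 (2E,4R,6Z)-8-[methoxy(methyl)amino]-6-methyl-8-oxoocta-2,6-dien-4-yl 2-methylprop-2-enoate, via ring-opened magnesium alkoxide 6 (not isolated)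
Conditions: Me(MeO)NH·HCl, i-PrMgCl, THF, −20 °C; then methacrylic anhydride, DMAP (cat.), −20 → 0 °C
Reagents that add atoms: N,O-dimethylhydroxylamine hydrochloride, CNOC.Cl; methacrylic anhydride, C=C(C)C(=O)OC(=O)C(C)=C
Why: Weinreb aminolysis of the lactone frees the C8 alkoxide, which is O-acylated in the same flask before it can relactonise; C8 and the Z olefin are untouched.

Step 4
Reactants: 7 (2E,4R,6Z)-8-[methoxy(methyl)amino]-6-methyl-8-oxoocta-2,6-dien-4-yl 2-methylprop-2-enoate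
Product: 9 (2R,4Z)-6-[methoxy(methyl)amino]-4-methyl-1,6-dioxohex-4-en-2-yl 2-methylprop-2-enoate, via secondary ozonide 8 (not isolated)
Conditions: O3, CH2Cl2, −78 °C (Sudan III end point); Me2S; product used crude
Reagents that add atoms: ozone, [O-][O+]=O
Why: Ozonolysis cleaves only the electron-rich propenyl C=C (the enamide and methacrylate C=C are carbonyl-conjugated and react far more slowly) and unveils C7 as an aldehyde under neutral conditions that do not epimerise C8.

Step 5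
Reactants: 10 ethyl diazoacetate
Product: 11 ethyl 2-diazo-3-hydroxypropanoate
Conditions: paraformaldehyde, DBU (10 mol%), MeCN, rt
Reagents that add atoms: formaldehyde (from paraformaldehyde), C=O
Why: Base-catalysed aldol-type addition of the diazoacetate carbanion to an aldehyde installs C13 at the alcohol level; no stereocentre is formed.

Step 6
Reactants: 11 ethyl 2-diazo-3-hydroxypropanoate
Product: 12 ethyl 3-(tert-butyldimethylsilyloxy)-2-diazopropanoate
Conditions: TBSCl, imidazole, CH2Cl2, 0 °C → rt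
Reagents that add atoms: tert-butyldimethylsilyl chloride, CC(C)(C)[Si](C)(C)Cl
Why: Standard silylation of the primary alcohol; TBS is chosen because silyloxide is a poor leaving group in the later dienolate step and the ether survives every step up to 15.

Step 7
Reactants: 9 (2R,4Z)-6-[methoxy(methyl)amino]-4-methyl-1,6-dioxohex-4-en-2-yl 2-methylprop-2-enoate; 12 ethyl 3-(tert-butyldimethylsilyloxy)-2-diazopropanoate
Product: 13 ethyl (4R,6Z)-2-(TBSO-methyl)-8-[methoxy(methyl)amino]-6-methyl-4-(methacryloyloxy)-3,8-dioxooct-6-enoate (C2 epimers)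
Conditions: SnCl2 (10 mol%), CH2Cl2, 0 °C → rt
Reagents that add atoms: none
Why: Roskamp homologation: the diazo carbon adds to the Lewis-acid-activated aldehyde and a 1,2-hydride shift with loss of N2 gives the β-keto ester, joining C7 to C11; the C11 centre is erased in step 8 and C8 is not enolised under these non-basic conditions.

Step 8
Reactants: 13 ethyl (4R,6Z)-2-(TBSO-methyl)-8-[methoxy(methyl)amino]-6-methyl-4-(methacryloyloxy)-3,8-dioxooct-6-enoate
Product: 14 ethyl (2Z,4R,6Z)-2-(TBSO-methyl)-8-[methoxy(methyl)amino]-6-methyl-4-(methacryloyloxy)-8-oxo-3-(triflyloxy)octa-2,6-dienoate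
Conditions: Tf2O, aq. LiOH, toluene, 5 °C
Reagents that add atoms: trifluoromethanesulfonic anhydride, O=S(=O)(OS(=O)(=O)C(F)(F)F)C(F)(F)F
Why: O-Triflation of the lithium-chelated (Z)-enolate of the β-keto ester places OTf cis to the ester (stereoselective enol triflate formation), which is the geometry needed for lactonisation after the C6–C7 bond is made; only the doubly activated C11–H is deprotonated.

Step 9
Reactants: 14 ethyl (2Z,4R,6Z)-2-(TBSO-methyl)-8-[methoxy(methyl)amino]-6-methyl-4-(methacryloyloxy)-8-oxo-3-(triflyloxy)octa-2,6-dienoate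
Product: 15 ethyl (2Z,4R,6Z)-2-(TBSO-methyl)-6-methyl-4-(methacryloyloxy)-8-oxo-3-(triflyloxy)octa-2,6-dienoate
Conditions: Cp2Zr(H)Cl (1.5 equiv), THF, rt, 15 min
Reagents that add atoms: none
Why: Schwartz reagent reduces the tertiary Weinreb amide to the aldehyde through a stable zirconated hemiaminal faster than it touches esters, the enol triflate or hindered alkenes (chemoselective amide-to-aldehyde reduction); the Z geometry is kept.

Step 10
Reactants: 16 3-methylbut-2-enal
Product: 17 tert-butyldimethyl[(1E)-3-methylbuta-1,3-dienyloxy]silane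
Conditions: TBSOTf, Et3N, Et2O, 0 °C → rt
Reagents that add atoms: tert-butyldimethylsilyl trifluoromethanesulfonate, CC(C)(C)[Si](C)(C)OS(=O)(=O)C(F)(F)F
Why: Soft γ-enolisation of the enal and O-silylation give the silyl dienol ether; no stereocentre is formed.

Step 11
Reactants: 15 ethyl (2Z,4R,6Z)-2-(TBSO-methyl)-6-methyl-4-(methacryloyloxy)-8-oxo-3-(triflyloxy)octa-2,6-dienoate; 17 tert-butyldimethyl[(1E)-3-methylbuta-1,3-dienyloxy]silane
Product: 18 ethyl (2Z,4R,6Z,8R,10E)-2-(TBSO-methyl)-8-hydroxy-6,10-dimethyl-4-(methacryloyloxy)-12-oxo-3-(triflyloxy)dodeca-2,6,10-trienoate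
Conditions: B-phenyl oxazaborolidinone from N-Ts-L-tryptophan (50 mol%), i-PrOH, EtCN, −78 °C
Reagents that add atoms: none
Why: Vinylogous Mukaiyama aldol of an aldehyde-derived silyl dienol ether under chiral oxazaborolidinone control: γ-attack on the Re face of the Z-enal sets C2 (R) by reagent control and gives the E-enal, with i-PrOH taking up the silyl group.

Step 12
Reactants: 18 ethyl (2Z,4R,6Z,8R,10E)-2-(TBSO-methyl)-8-hydroxy-6,10-dimethyl-4-(methacryloyloxy)-12-oxo-3-(triflyloxy)dodeca-2,6,10-trienoate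
Product: 19 ethyl (2Z,4R,6Z,8R,10E)-8-acetoxy-2-(TBSO-methyl)-6,10-dimethyl-4-(methacryloyloxy)-12-oxo-3-(triflyloxy)dodeca-2,6,10-trienoate
Conditions: Ac2O, pyridine, DMAP (cat.), CH2Cl2, 0 °C
Reagents that add atoms: acetic anhydride, CC(=O)OC(C)=O
Why: DMAP-catalysed acetylation of the only free hydroxyl; C2 is not affected.

Step 13
Reactants: 19 ethyl (2Z,4R,6Z,8R,10E)-8-acetoxy-2-(TBSO-methyl)-6,10-dimethyl-4-(methacryloyloxy)-12-oxo-3-(triflyloxy)dodeca-2,6,10-trienoate
Product: 20 ethyl (2Z,4R,6Z,8R)-8-acetoxy-2-(TBSO-methyl)-9-[(2S,3R)-3-formyl-2-methyloxiran-2-yl]-6-methyl-4-(methacryloyloxy)-3-(triflyloxy)nona-2,6-dienoate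
Conditions: [(3,5-(CF3)2C6H3CH2)2NH2][(R)-TRIP] (10 mol%, antipode that gives the 2R,3S epoxy aldehyde), t-BuOOH, dioxane, 35 °C
Reagents that add atoms: tert-butyl hydroperoxide, CC(C)(C)OO
Why: Iminium-activated nucleophilic epoxidation of the β,β-disubstituted enal under chiral phosphate counter-anion control (ACDC epoxidation) gives the trans-epoxide and sets C4 (S) and C5 by catalyst control; the other alkenes are not activated by the amine.

Step 14
Reactants: 20 ethyl (2Z,4R,6Z,8R)-8-acetoxy-2-(TBSO-methyl)-9-[(2S,3R)-3-formyl-2-methyloxiran-2-yl]-6-methyl-4-(methacryloyloxy)-3-(triflyloxy)nona-2,6-dienoate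
Product: 23 (1(10)Z,2R,4S,5E,8R)-2-acetoxy-13-(tert-butyldimethylsilyloxy)-4-hydroxy-8-(methacryloyloxy)germacra-1(10),5,7(11)-trien-12,6-olide, via macrocyclic chromium alkoxide 21 (not isolated), via epoxy butenolide 22 (not isolated)
Conditions: CrCl2 (8 equiv), NiCl2 (2 mol%), DMF–THF, 2 mM (slow addition), rt; then DBU (10 equiv), rt
Reagents that add atoms: none
Why: Proposed new method: Ni(0) inserts into the C7–OTf bond and transmetalation gives a C7 alkenyl-Cr(III) that adds to the C6 aldehyde (closing the ten-membered ring at the bond made by farnesyl C1–C10 cyclisation), the C6 chromium alkoxide sits cis to the ester and lactonises, and DBU then removes the vinylogously acidic H-6 so that the furanolate opens the 4,5-epoxide (C5–O cleaved, C4–O kept, giving 4S-OH and the ring-cis Δ5 olefin; both C6 epimers converge and the new C6 centre is erased) — closest known reactions are Nozaki–Hiyama–Kishi macrocyclisations of alkenyl triflates, butenolide formation from (Z)-β-metallo-acrylates and aldehydes, and the base-induced glaucolide → hirsutinolide-type epoxide opening.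

Step 15
Reactants: 23 (1(10)Z,2R,4S,5E,8R)-2-acetoxy-13-(tert-butyldimethylsilyloxy)-4-hydroxy-8-(methacryloyloxy)germacra-1(10),5,7(11)-trien-12,6-olide
Product: 24 (1(10)Z,2R,4S,5E,8R)-2-acetoxy-4,13-dihydroxy-8-(methacryloyloxy)germacra-1(10),5,7(11)-trien-12,6-olide (CNP0122447.1)
Conditions: HF·pyridine, pyridine, THF, 0 °C
Reagents that add atoms: none
Why: Fluoride-mediated desilylation of the primary allylic TBS ether under buffered, non-basic conditions that avoid 8→13 acyl migration and leave the acetate, methacrylate, enol lactone and tertiary allylic alcohol intact.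

## Compound list

1 | methyl 3-methylbut-2-enoate | CC(C)=CC(=O)OC | starting material
2 | 1-methoxy-3-methyl-1-(trimethylsilyloxy)buta-1,3-diene (E/Z mixture) | C=C(C)C=C(OC)O[Si](C)(C)C | intermediate
3 | (E)-but-2-enal | C/C=C/C=O | starting material
4 | copper(I) alkoxide of methyl (2Z,5R,6E)-5-hydroxy-3-methylocta-2,6-dienoate (drawn as the alcohol) | O[C@@H](/C=C/C)C/C(C)=C\C(=O)OC | intermediate
5 | (6R)-4-methyl-6-[(1E)-prop-1-enyl]-5,6-dihydro-2H-pyran-2-one | O1[C@@H](/C=C/C)CC(C)=CC1=O | intermediate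
6 | chloromagnesium alkoxide of (2Z,5R,6E)-5-hydroxy-N-methoxy-N,3-dimethylocta-2,6-dienamide (drawn as the alcohol) | O[C@@H](/C=C/C)C/C(C)=C\C(=O)N(C)OC | intermediate
7 | (2E,4R,6Z)-8-[methoxy(methyl)amino]-6-methyl-8-oxoocta-2,6-dien-4-yl 2-methylprop-2-enoate | C=C(C)C(=O)O[C@@H](/C=C/C)C/C(C)=C\C(=O)N(C)OC | intermediate
8 | 1,2,4-trioxolane (secondary ozonide) of 7 at the propenyl C=C | C=C(C)C(=O)O[C@@H](C1OOC(C)O1)C/C(C)=C\C(=O)N(C)OC | intermediate
9 | (2R,4Z)-6-[methoxy(methyl)amino]-4-methyl-1,6-dioxohex-4-en-2-yl 2-methylprop-2-enoate | C=C(C)C(=O)O[C@@H](C=O)C/C(C)=C\C(=O)N(C)OC | intermediate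
10 | ethyl diazoacetate | CCOC(=O)C=[N+]=[N-] | starting material
11 | ethyl 2-diazo-3-hydroxypropanoate | CCOC(=O)C(CO)=[N+]=[N-] | intermediate
12 | ethyl 3-(tert-butyldimethylsilyloxy)-2-diazopropanoate | CCOC(=O)C(CO[Si](C)(C)C(C)(C)C)=[N+]=[N-] | intermediate
13 | ethyl (4R,6Z)-2-(TBSO-methyl)-8-[methoxy(methyl)amino]-6-methyl-4-(methacryloyloxy)-3,8-dioxooct-6-enoate (C2 epimers) | C=C(C)C(=O)O[C@@H](C(=O)C(CO[Si](C)(C)C(C)(C)C)C(=O)OCC)C/C(C)=C\C(=O)N(C)OC | intermediate
14 | ethyl (2Z,4R,6Z)-2-(TBSO-methyl)-8-[methoxy(methyl)amino]-6-methyl-4-(methacryloyloxy)-8-oxo-3-(triflyloxy)octa-2,6-dienoate | C=C(C)C(=O)O[C@@H](/C(OS(=O)(=O)C(F)(F)F)=C(\CO[Si](C)(C)C(C)(C)C)C(=O)OCC)C/C(C)=C\C(=O)N(C)OC | intermediate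
15 | ethyl (2Z,4R,6Z)-2-(TBSO-methyl)-6-methyl-4-(methacryloyloxy)-8-oxo-3-(triflyloxy)octa-2,6-dienoate | C=C(C)C(=O)O[C@@H](/C(OS(=O)(=O)C(F)(F)F)=C(\CO[Si](C)(C)C(C)(C)C)C(=O)OCC)C/C(C)=C\C=O | intermediate
16 | 3-methylbut-2-enal | CC(C)=CC=O | starting material
17 | tert-butyldimethyl[(1E)-3-methylbuta-1,3-dienyloxy]silane | C=C(C)/C=C/O[Si](C)(C)C(C)(C)C | intermediate
18 | ethyl (2Z,4R,6Z,8R,10E)-2-(TBSO-methyl)-8-hydroxy-6,10-dimethyl-4-(methacryloyloxy)-12-oxo-3-(triflyloxy)dodeca-2,6,10-trienoate | C=C(C)C(=O)O[C@@H](/C(OS(=O)(=O)C(F)(F)F)=C(\CO[Si](C)(C)C(C)(C)C)C(=O)OCC)C/C(C)=C\[C@H](O)C/C(C)=C/C=O | intermediate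
19 | ethyl (2Z,4R,6Z,8R,10E)-8-acetoxy-2-(TBSO-methyl)-6,10-dimethyl-4-(methacryloyloxy)-12-oxo-3-(triflyloxy)dodeca-2,6,10-trienoate | C=C(C)C(=O)O[C@@H](/C(OS(=O)(=O)C(F)(F)F)=C(\CO[Si](C)(C)C(C)(C)C)C(=O)OCC)C/C(C)=C\[C@H](OC(C)=O)C/C(C)=C/C=O | intermediate
20 | ethyl (2Z,4R,6Z,8R)-8-acetoxy-2-(TBSO-methyl)-9-[(2S,3R)-3-formyl-2-methyloxiran-2-yl]-6-methyl-4-(methacryloyloxy)-3-(triflyloxy)nona-2,6-dienoate | C=C(C)C(=O)O[C@@H](/C(OS(=O)(=O)C(F)(F)F)=C(\CO[Si](C)(C)C(C)(C)C)C(=O)OCC)C/C(C)=C\[C@H](OC(C)=O)C[C@]1(C)O[C@H]1C=O | intermediate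
21 | chromium(III) alkoxide of ethyl (1(10)Z,2R,4S,5S,8R)-2-acetoxy-13-(TBSO)-4,5-epoxy-6-hydroxy-8-(methacryloyloxy)germacra-1(10),7(11)-dien-12-oate, C6 epimers, C6 cis to the ester across C7=C11 (drawn as the alcohol) | C=C(C)C(=O)O[C@@H]1C/C(C)=C\[C@H](OC(C)=O)C[C@]2(C)O[C@H]2C(O)/C1=C(\C(=O)OCC)CO[Si](C)(C)C(C)(C)C | intermediate
22 | (1(10)Z,2R,4S,5S,8R)-2-acetoxy-13-(TBSO)-4,5-epoxy-8-(methacryloyloxy)germacra-1(10),7(11)-dien-12,6-olide, C6 epimers | C=C(C)C(=O)O[C@@H]1C/C(C)=C\[C@H](OC(C)=O)C[C@]2(C)O[C@H]2C2OC(=O)C(CO[Si](C)(C)C(C)(C)C)=C12 | intermediate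
23 | (1(10)Z,2R,4S,5E,8R)-2-acetoxy-13-(tert-butyldimethylsilyloxy)-4-hydroxy-8-(methacryloyloxy)germacra-1(10),5,7(11)-trien-12,6-olide | C=C(C)C(=O)O[C@@H]1C/C(C)=C\[C@H](OC(C)=O)C[C@](C)(O)/C=C2/OC(=O)C(CO[Si](C)(C)C(C)(C)C)=C21 | intermediate
24 | (1(10)Z,2R,4S,5E,8R)-2-acetoxy-4,13-dihydroxy-8-(methacryloyloxy)germacra-1(10),5,7(11)-trien-12,6-olide (CNP0122447.1) | C=C(C)C(=O)O[C@@H]1C/C(C)=C\[C@H](OC(C)=O)C[C@](C)(O)/C=C2/OC(=O)C(CO)=C21 | target

## Step count and risks

Total step count: 15. Longest linear sequence: 12 steps (1–4, 7–9, 11–15).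

The three steps most likely to fail:

Step 14 is the riskiest: Cr(II) may reduce the α,β-epoxy aldehyde, the ten-membered closure may lose to oligomerisation, and the C7 alkenyl-metal carries an allylic acyloxy group. The fallback sets out from 19 and closes the ring before the C4 oxygen is introduced. Ni/Cr closure of enal 19 with lactonisation in the flask gives (1(10)Z,2R,4E,8R)-2-acetoxy-13-(TBSO)-8-(methacryloyloxy)germacra-1(10),4,7(11)-trien-12,6-olide F1. Reagent-controlled Shi epoxidation of its E-trisubstituted 4,5-olefin (the Z-configured, acetoxy-flanked 1(10)-olefin is a poor Shi substrate; ketone antipode chosen for the 4S,5S epoxide) then gives 22. There the fallback comes back to the route, and DBU completes the conversion to 23.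

Step 13 may fail because the ammonium catalyst could engage the δ-acetoxy enal through a dienamine or attack the enol triflate. The fallback sets out from 19 and replaces the one-step enal epoxidation by an allylic-alcohol route. Luche reduction (NaBH4, CeCl3, MeOH, −78 °C) gives ethyl (2Z,4R,6Z,8R,10E)-8-acetoxy-2-(TBSO-methyl)-12-hydroxy-6,10-dimethyl-4-(methacryloyloxy)-3-(triflyloxy)dodeca-2,6,10-trienoate F2. Sharpless epoxidation with L-(+)-diethyl tartrate (Ti(O-i-Pr)4, t-BuOOH, −20 °C) gives the (2S,3S)-epoxy alcohol ethyl (2Z,4R,6Z,8R)-8-acetoxy-2-(TBSO-methyl)-9-[(2S,3S)-3-(hydroxymethyl)-2-methyloxiran-2-yl]-6-methyl-4-(methacryloyloxy)-3-(triflyloxy)nona-2,6-dienoate F3. Dess–Martin oxidation then returns to 20.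

Step 7 may fail because the α-substituted, β-silyloxy diazo ester is a sluggish and Lewis-acid-sensitive Roskamp partner. The fallback sets out from 9 and builds the C7–C11 bond by aldol chemistry. A Mukaiyama aldol with the trimethylsilyl ketene acetal of ethyl 3-(tert-butyldimethylsilyloxy)propanoate (BF3·OEt2, CH2Cl2, −78 °C) gives ethyl (4R,6Z)-2-(TBSO-methyl)-3-hydroxy-8-[methoxy(methyl)amino]-6-methyl-4-(methacryloyloxy)-8-oxooct-6-enoate F4 (C2/C3 epimers). Dess–Martin oxidation then returns to 13.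

## Further compounds

F1 | step 14 | (1(10)Z,2R,4E,8R)-2-acetoxy-13-(TBSO)-8-(methacryloyloxy)germacra-1(10),4,7(11)-trien-12,6-olide, C6 epimers | C=C(C)C(=O)O[C@@H]1C/C(C)=C\[C@H](OC(C)=O)C/C(C)=C/C2OC(=O)C(CO[Si](C)(C)C(C)(C)C)=C12
F2 | step 13 | ethyl (2Z,4R,6Z,8R,10E)-8-acetoxy-2-(TBSO-methyl)-12-hydroxy-6,10-dimethyl-4-(methacryloyloxy)-3-(triflyloxy)dodeca-2,6,10-trienoate | C=C(C)C(=O)O[C@@H](/C(OS(=O)(=O)C(F)(F)F)=C(\CO[Si](C)(C)C(C)(C)C)C(=O)OCC)C/C(C)=C\[C@H](OC(C)=O)C/C(C)=C/CO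
F3 | step 13 | ethyl (2Z,4R,6Z,8R)-8-acetoxy-2-(TBSO-methyl)-9-[(2S,3S)-3-(hydroxymethyl)-2-methyloxiran-2-yl]-6-methyl-4-(methacryloyloxy)-3-(triflyloxy)nona-2,6-dienoate | C=C(C)C(=O)O[C@@H](/C(OS(=O)(=O)C(F)(F)F)=C(\CO[Si](C)(C)C(C)(C)C)C(=O)OCC)C/C(C)=C\[C@H](OC(C)=O)C[C@]1(C)O[C@H]1CO
F4 | step 7 | ethyl (4R,6Z)-2-(TBSO-methyl)-3-hydroxy-8-[methoxy(methyl)amino]-6-methyl-4-(methacryloyloxy)-8-oxooct-6-enoate, C2/C3 epimers | C=C(C)C(=O)O[C@@H](C(O)C(CO[Si](C)(C)C(C)(C)C)C(=O)OCC)C/C(C)=C\C(=O)N(C)OC
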